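**Retrosynthetic overview**
- Target ⇐ 5Z-oxocene dibromide: a bromonium triggers transannular ring contraction to a tricyclic oxonium ion, and water re-expands it to the oxocane (sets C9–OH and C10–Br); C3–Br is installed just before by Appel inversion.
- Oxocene ⇐ eight-membered reductive etherification of a keto silyl ether (forms O–C6, sets C6).
- Keto silyl ether ⇐ Z-selective Wittig union of a 3-oxooxolane acetaldehyde (C1–C9) with a C10–C15 ylide that already carries C12–O and C13–Br.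
- C1–C9 ⇐ furan + an epoxy alkynol (Sharpless kinetic resolution), then a singlet-oxygen/oxa-Michael cascade; C10–C15 ⇐ (Z)-hex-3-en-1-ol by asymmetric epoxidation and bromide opening.
- Ring order: oxolane (ring A) first, oxocene second, saturated oxocane last.

Assumption: C1–C15 in the Why lines are the target's chain positions (C1 = alkyne CH, C15 = methyl), Oa is the oxocane oxygen and Ob the oxolane oxygen; compound names use their own locants.

**Step 1**
Reactants: 1 (±)-pent-1-en-4-yn-3-ol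
Product: 2 (1S)-1-[(2R)-oxiran-2-yl]prop-2-yn-1-ol
Conditions: Ti(OiPr)4 (10 mol%), L-(+)-diisopropyl tartrate (14 mol%), t-BuOOH (0.45 equiv), 4 Å MS, CH2Cl2, −20 °C
Reagents that add atoms: tert-butyl hydroperoxide, CC(C)(C)OO
Why: Sharpless asymmetric epoxidation run as a kinetic resolution: with the L-(+)-tartrate catalyst the (R)-carbinol is epoxidised fast and anti (erythro) to its hydroxyl, which sets C3 (S) and C4 (R) together and leaves (S)-1 behind.

**Step 2**
Reactants: 2 (1S)-1-[(2R)-oxiran-2-yl]prop-2-yn-1-ol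
Product: 3 {[(1S)-1-[(2R)-oxiran-2-yl]prop-2-yn-1-yl]oxy}tri(propan-2-yl)silane
Conditions: TIPSOTf, 2,6-lutidine, CH2Cl2, −78 → 0 °C
Reagents that add atoms: triisopropylsilyl trifluoromethanesulfonate, CC(C)[Si](OS(=O)(=O)C(F)(F)F)(C(C)C)C(C)C
Why: Silyl ether formation at the only hydroxyl; the bulky, non-participating TIPS ether keeps O3 out of the oxa-Michael step 4 and the oxocarbenium step 11.

**Step 3**
Reactants: 3 {[(1S)-1-[(2R)-oxiran-2-yl]prop-2-yn-1-yl]oxy}tri(propan-2-yl)silane; 4 furan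
Product: 6 (2R,3S)-1-(furan-2-yl)-3-(triisopropylsilyloxy)pent-4-yn-2-ol, via furan-2-yllithium 5 (not isolated)
Conditions: 4 (3.2 equiv), n-BuLi (3.0 equiv), THF, 0 °C; then 3, CuI (10 mol%), −40 → 0 °C; aq. NH4Cl
Reagents that add atoms: none
Why: Copper-catalysed SN2 opening of the terminal epoxide by the furyl anion at C5 (one equivalent is used up by the alkyne C–H and returned on work-up), which leaves C4 as the free (R)-carbinol.

**Step 4**
Reactants: 6 (2R,3S)-1-(furan-2-yl)-3-(triisopropylsilyloxy)pent-4-yn-2-ol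
Product: 9 2-[(2R,5R)-3-oxo-5-[(1S)-1-(triisopropylsilyloxy)prop-2-yn-1-yl]oxolan-2-yl]acetaldehyde, via furan endoperoxide 7 (not isolated), via (Z)-4-oxoenal 8 (not isolated)
Conditions: O2, tetraphenylporphyrin (cat.), visible light, CH2Cl2, −78 °C; Me2S, −78 °C → rt; then Et3N (0.2 equiv), rt
Reagents that add atoms: dioxygen, O=O
Why: Photooxygenation of the furan, reduction of the endoperoxide to the cis-enedione and intramolecular oxa-Michael addition of the C4 hydroxyl to C7 give the oxolan-3-one; C7 can equilibrate (enolisation, retro-Michael) and settles in the 2,5-cis arrangement.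

**Step 5**
Reactants: 10 (3Z)-hex-3-en-1-ol
Product: 11 2-[(2S,3R)-3-ethyloxiran-2-yl]ethan-1-ol
Conditions: VO(OiPr)3 (1 mol%), C2-symmetric bis-hydroxamic acid ligand from trans-cyclohexane-1,2-diamine (2 mol%, the antipode that gives the (2S,3R)-oxirane), cumene hydroperoxide, toluene, rt
Reagents that add atoms: cumene hydroperoxide, CC(C)(OO)c1ccccc1
Why: Hydroxyl-directed vanadium-catalysed asymmetric epoxidation of a Z-homoallylic alcohol: the ligand chooses the alkene face and the cis-epoxide fixes C12 (S) and, for later inversion, C13 (R).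

**Step 6**
Reactants: 11 2-[(2S,3R)-3-ethyloxiran-2-yl]ethan-1-ol
Product: 12 (3S,4S)-4-bromohexane-1,3-diol
Conditions: MgBr2·OEt2 (1.5 equiv), Et2O, −20 → 0 °C; aq. NH4Cl
Reagents that add atoms: magnesium bromide, Br[Mg]Br
Why: Chelation-controlled SN2 opening of the 3,4-epoxy alcohol (magnesium bridges the hydroxyl and the epoxide oxygen): bromide enters the distal carbon C13 with inversion and the C12–O bond is untouched, giving the threo bromohydrin.

**Step 7**
Reactants: 12 (3S,4S)-4-bromohexane-1,3-diol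
Product: 13 (3S,4S)-4-bromo-1-iodohexan-3-ol
Conditions: I2, PPh3, imidazole, CH2Cl2, −10 °C
Reagents that add atoms: iodine, II
Why: Appel-type iodination (Garegg–Samuelsson conditions) is selective for the primary hydroxyl and does not touch the stereocentres.

**Step 8**
Reactants: 13 (3S,4S)-4-bromo-1-iodohexan-3-ol
Product: 14 {[(3S,4S)-4-bromo-1-iodohexan-3-yl]oxy}triethylsilane
Conditions: Et3SiCl, imidazole, CH2Cl2, 0 °C
Reagents that add atoms: chlorotriethylsilane, CC[Si](Cl)(CC)CC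
Why: Silyl ether formation; the triethylsilyl ether protects O12 during ylide chemistry and is the reacting group in the reductive etherification of step 11.

**Step 9**
Reactants: 14 {[(3S,4S)-4-bromo-1-iodohexan-3-yl]oxy}triethylsilane
Product: 15 [(3S,4S)-4-bromo-3-(triethylsilyloxy)hexyl]triphenylphosphonium iodide
Conditions: PPh3, MeCN, 70 °C
Reagents that add atoms: triphenylphosphine, c1ccc(cc1)P(c1ccccc1)c1ccccc1
Why: SN2 quaternisation of the primary iodide; the hindered secondary bromide reacts far more slowly.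

**Step 10**
Reactants: 15 [(3S,4S)-4-bromo-3-(triethylsilyloxy)hexyl]triphenylphosphonium iodide; 9 2-[(2R,5R)-3-oxo-5-[(1S)-1-(triisopropylsilyloxy)prop-2-yn-1-yl]oxolan-2-yl]acetaldehyde
Product: 17 (2R,5R)-2-[(2Z,5S,6S)-6-bromo-5-(triethylsilyloxy)oct-2-en-1-yl]-5-[(1S)-1-(triisopropylsilyloxy)prop-2-yn-1-yl]oxolan-3-one, via phosphorus ylide 16 (not isolated)
Conditions: NaN(SiMe3)2, THF, −78 °C; then 9, −78 → −20 °C
Reagents that add atoms: none
Why: Wittig olefination with a non-stabilised ylide under lithium-free conditions gives the (9Z)-alkene and takes the aldehyde in preference to the ketone at −78 °C.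

**Step 11**
Reactants: 17 (2R,5R)-2-[(2Z,5S,6S)-6-bromo-5-(triethylsilyloxy)oct-2-en-1-yl]-5-[(1S)-1-(triisopropylsilyloxy)prop-2-yn-1-yl]oxolan-3-one
Product: 19 (1R,3S,5Z,8R,10R)-3-[(1S)-1-bromopropyl]-10-[(1S)-1-(triisopropylsilyloxy)prop-2-yn-1-yl]-2,9-dioxabicyclo[6.3.0]undec-5-ene, via oxocarbenium ion 18 (not isolated)
Conditions: Et3SiH (5 equiv), TMSOTf (0.3 equiv), CH2Cl2 (0.002 M), −78 → −30 °C
Reagents that add atoms: none
Why: Intramolecular reductive etherification (silyl ether + ketone → oxocarbenium ion → silane reduction): the Z-alkene and the cis ring template favour closure to the eight-membered oxocarbenium ion, and hydride adds to C6 from the convex face opposite the C4 side chain, giving the cis-fused (6R) junction with C12 already fixed.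

**Step 12**
Reactants: 19 (1R,3S,5Z,8R,10R)-3-[(1S)-1-bromopropyl]-10-[(1S)-1-(triisopropylsilyloxy)prop-2-yn-1-yl]-2,9-dioxabicyclo[6.3.0]undec-5-ene
Product: 20 (1S)-1-[(1R,3S,5Z,8R,10R)-3-[(1S)-1-bromopropyl]-2,9-dioxabicyclo[6.3.0]undec-5-en-10-yl]prop-2-yn-1-ol
Conditions: Bu4NF, AcOH (1:1), THF, 0 °C → rt
Reagents that add atoms: none
Why: Fluoride-mediated desilylation; buffering with acetic acid protects the secondary bromide from elimination.

**Step 13**
Reactants: 20 (1S)-1-[(1R,3S,5Z,8R,10R)-3-[(1S)-1-bromopropyl]-2,9-dioxabicyclo[6.3.0]undec-5-en-10-yl]prop-2-yn-1-ol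
Product: 21 (1R,3S,5Z,8R,10R)-10-[(1R)-1-bromoprop-2-yn-1-yl]-3-[(1S)-1-bromopropyl]-2,9-dioxabicyclo[6.3.0]undec-5-ene
Conditions: CBr4, PPh3, CH2Cl2, 0 °C
Reagents that add atoms: carbon tetrabromide, BrC(Br)(Br)Br
Why: Appel reaction: SN2 displacement of the oxyphosphonium by bromide inverts C3 from S to R.

**Step 14**
Reactants: 21 (1R,3S,5Z,8R,10R)-10-[(1R)-1-bromoprop-2-yn-1-yl]-3-[(1S)-1-bromopropyl]-2,9-dioxabicyclo[6.3.0]undec-5-ene
Product: 23 (1R,3S,5S,6R,8R,10R)-5-bromo-10-[(1R)-1-bromoprop-2-yn-1-yl]-3-[(1S)-1-bromopropyl]-2,9-dioxabicyclo[6.3.0]undecan-6-ol, via tricyclic oxonium ion 22 (not isolated)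
Conditions: Et2SBr·SbCl5Br (BDSB, 1.1 equiv), MeNO2, −25 °C, 5 min; then H2O–THF (1:4), −25 → 0 °C
Reagents that add atoms: bromodiethylsulfonium bromopentachloroantimonate, CC[S+](Br)CC.Cl[Sb-](Cl)(Cl)(Cl)(Cl)Br; water, O
Why: Proposed new method: the bromonium ion of the ring alkene is opened transannularly by Oa at C9 (only this five-membered closure is possible, so bromine must end on C10, and the alkene face that places the new oxolanium ring anti to ring A is expected to be preferred), which contracts the oxocene to a 5/5/5-fused oxonium ion, and water then cleaves the central O–C9 bond by SN2 with inversion, re-expanding to the oxocane with OH and Br syn (9R,10S); site selectivity of the water attack (C9 against C6 and C12) is the unproven part, and the closest known reaction types are bromonium-induced transannular oxonium formation–fragmentation of medium-ring ene-ethers and the BDSB-induced oxolane-to-oxocane ring expansion ended by a tethered carbonate.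

**Compound list**
1 | (±)-pent-1-en-4-yn-3-ol | C=CC(O)C#C | starting material
2 | (1S)-1-[(2R)-oxiran-2-yl]prop-2-yn-1-ol | C#C[C@H](O)[C@H]1CO1 | intermediate
3 | {[(1S)-1-[(2R)-oxiran-2-yl]prop-2-yn-1-yl]oxy}tri(propan-2-yl)silane | C#C[C@H](O[Si](C(C)C)(C(C)C)C(C)C)[C@H]1CO1 | intermediate
4 | furan | c1ccoc1 | starting material
5 | furan-2-yllithium | [Li]c1ccco1 | intermediate
6 | (2R,3S)-1-(furan-2-yl)-3-(triisopropylsilyloxy)pent-4-yn-2-ol | C#C[C@H](O[Si](C(C)C)(C(C)C)C(C)C)[C@H](O)Cc1ccco1 | intermediate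
7 | (2R,3S)-3-(triisopropylsilyloxy)-1-(2,3,7-trioxabicyclo[2.2.1]hept-5-en-1-yl)pent-4-yn-2-ol (furan endoperoxide, both bridgehead epimers) | C#C[C@H](O[Si](C(C)C)(C(C)C)C(C)C)[C@H](O)CC12OOC(C=C1)O2 | intermediate
8 | (2Z,6R,7S)-6-hydroxy-4-oxo-7-(triisopropylsilyloxy)non-2-en-8-ynal | C#C[C@H](O[Si](C(C)C)(C(C)C)C(C)C)[C@H](O)CC(=O)/C=C\C=O | intermediate
9 | 2-[(2R,5R)-3-oxo-5-[(1S)-1-(triisopropylsilyloxy)prop-2-yn-1-yl]oxolan-2-yl]acetaldehyde | C#C[C@H](O[Si](C(C)C)(C(C)C)C(C)C)[C@H]1CC(=O)[C@@H](CC=O)O1 | intermediate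
10 | (3Z)-hex-3-en-1-ol | CC/C=C\CCO | starting material
11 | 2-[(2S,3R)-3-ethyloxiran-2-yl]ethan-1-ol | CC[C@H]1O[C@H]1CCO | intermediate
12 | (3S,4S)-4-bromohexane-1,3-diol | CC[C@H](Br)[C@@H](O)CCO | intermediate
13 | (3S,4S)-4-bromo-1-iodohexan-3-ol | CC[C@H](Br)[C@@H](O)CCI | intermediate
14 | {[(3S,4S)-4-bromo-1-iodohexan-3-yl]oxy}triethylsilane | CC[C@H](Br)[C@@H](O[Si](CC)(CC)CC)CCI | intermediate
15 | [(3S,4S)-4-bromo-3-(triethylsilyloxy)hexyl]triphenylphosphonium iodide | CC[C@H](Br)[C@@H](O[Si](CC)(CC)CC)CC[P+](c1ccccc1)(c1ccccc1)c1ccccc1.[I-] | intermediate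
16 | [(3S,4S)-4-bromo-3-(triethylsilyloxy)hexylidene]triphenyl-λ5-phosphane (ylide) | CC[C@H](Br)[C@@H](O[Si](CC)(CC)CC)CC=P(c1ccccc1)(c1ccccc1)c1ccccc1 | intermediate
17 | (2R,5R)-2-[(2Z,5S,6S)-6-bromo-5-(triethylsilyloxy)oct-2-en-1-yl]-5-[(1S)-1-(triisopropylsilyloxy)prop-2-yn-1-yl]oxolan-3-one | C#C[C@H](O[Si](C(C)C)(C(C)C)C(C)C)[C@H]1CC(=O)[C@@H](C/C=C\C[C@H](O[Si](CC)(CC)CC)[C@@H](Br)CC)O1 | intermediate
18 | eight-membered oxocarbenium ion (O2=C1 in the locants of 19), triflate salt | C#C[C@H](O[Si](C(C)C)(C(C)C)C(C)C)[C@H]1CC2=[O+][C@H]([C@@H](Br)CC)C/C=C\C[C@H]2O1.[O-]S(=O)(=O)C(F)(F)F | intermediate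
19 | (1R,3S,5Z,8R,10R)-3-[(1S)-1-bromopropyl]-10-[(1S)-1-(triisopropylsilyloxy)prop-2-yn-1-yl]-2,9-dioxabicyclo[6.3.0]undec-5-ene | C#C[C@H](O[Si](C(C)C)(C(C)C)C(C)C)[C@H]1C[C@H]2O[C@H]([C@@H](Br)CC)C/C=C\C[C@H]2O1 | intermediate
20 | (1S)-1-[(1R,3S,5Z,8R,10R)-3-[(1S)-1-bromopropyl]-2,9-dioxabicyclo[6.3.0]undec-5-en-10-yl]prop-2-yn-1-ol | C#C[C@H](O)[C@H]1C[C@H]2O[C@H]([C@@H](Br)CC)C/C=C\C[C@H]2O1 | intermediate
21 | (1R,3S,5Z,8R,10R)-10-[(1R)-1-bromoprop-2-yn-1-yl]-3-[(1S)-1-bromopropyl]-2,9-dioxabicyclo[6.3.0]undec-5-ene | C#C[C@@H](Br)[C@H]1C[C@H]2O[C@H]([C@@H](Br)CC)C/C=C\C[C@H]2O1 | intermediate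
22 | tricyclic oxonium ion (O2 of 21 bonded to C1, C3 and C6; Br on C5), bromopentachloroantimonate salt | C#C[C@@H](Br)[C@H]1C[C@H]2[O+]3[C@H]([C@@H](Br)CC)C[C@H](Br)[C@@H]3C[C@H]2O1.Cl[Sb-](Cl)(Cl)(Cl)(Cl)Br | intermediate
23 | (1R,3S,5S,6R,8R,10R)-5-bromo-10-[(1R)-1-bromoprop-2-yn-1-yl]-3-[(1S)-1-bromopropyl]-2,9-dioxabicyclo[6.3.0]undecan-6-ol | C#C[C@@H](Br)[C@H]1C[C@H]2O[C@H]([C@@H](Br)CC)C[C@H](Br)[C@H](O)C[C@H]2O1 | target

**Total step count:** 14. **Longest linear sequence:** 10 (steps 5–14).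

**Steps most likely to fail and fallbacks**

Step 14 (the proposed new step). Water may open the oxonium ion at C6 or C12 instead of C9, or the bromonium ion may be captured before Oa participates. The fallback uses known chemistry, sets out from 21 and comes back at 23. NBS in acetone–water gives, by ordinary anti bromohydrin addition, the C9-epimeric (6S)-bromohydrin F1 (regioisomers removed by chromatography). Dess–Martin periodinane oxidises it to the α-bromo ketone F2. NaBH4 with CeCl3·7H2O in MeOH at −78 °C then delivers hydride anti to the C–Br bond and gives the cis bromohydrin 23.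

Step 11. Direct closure of an eight-membered ring by reductive etherification may lose to intermolecular etherification or simple ketone reduction. The fallback sets out from 17 and comes back at 19 by the hydroxy dithioketal route that is established for oxocenes. EtSH and Zn(OTf)2 convert the ketone (with loss of the triethylsilyl group) into the hydroxy dithioketal F3. Dimethyl(methylthio)sulfonium tetrafluoroborate with 2,6-di-tert-butyl-4-methylpyridine in CH2Cl2 closes the ring to the mixed O,S-ketal F4. mCPBA (2 equiv, −78 °C) gives the sulfone F5, and Et3SiH with BF3·OEt2 reduces it through the same oxocarbenium ion to 19.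

Step 1. The ethynyl group is small, so the kinetic resolution may be only moderately selective, and 2 is volatile and water-soluble. The fallback sets out from 1 and comes back at 3. EtMgBr (2.1 equiv) then Me3SiCl (1 equiv) gives the C-silylated (±)-alkynol F6, a bulkier and better-behaved substrate for the same Sharpless kinetic resolution. That resolution gives the epoxy alcohol F7, TIPSOTf with 2,6-lutidine gives the silyl ether F8, and K2CO3 in MeOH removes the alkyne silyl group to give 3.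

**Further compounds**
F1 | step 14 | (1R,3S,5S,6S,8R,10R)-5-bromo-10-[(1R)-1-bromoprop-2-yn-1-yl]-3-[(1S)-1-bromopropyl]-2,9-dioxabicyclo[6.3.0]undecan-6-ol | C#C[C@@H](Br)[C@H]1C[C@H]2O[C@H]([C@@H](Br)CC)C[C@H](Br)[C@@H](O)C[C@H]2O1
F2 | step 14 | (1R,3S,5S,8R,10R)-5-bromo-10-[(1R)-1-bromoprop-2-yn-1-yl]-3-[(1S)-1-bromopropyl]-2,9-dioxabicyclo[6.3.0]undecan-6-one | C#C[C@@H](Br)[C@H]1C[C@H]2O[C@H]([C@@H](Br)CC)C[C@H](Br)C(=O)C[C@H]2O1
F3 | step 11 | (2Z,5S,6S)-1-[(2R,5R)-3,3-bis(ethylsulfanyl)-5-[(1S)-1-(triisopropylsilyloxy)prop-2-yn-1-yl]oxolan-2-yl]-6-bromooct-2-en-5-ol | C#C[C@H](O[Si](C(C)C)(C(C)C)C(C)C)[C@H]1CC(SCC)(SCC)[C@@H](C/C=C\C[C@H](O)[C@@H](Br)CC)O1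
F4 | step 11 | (3S,5Z,8R,10R)-3-[(1S)-1-bromopropyl]-1-(ethylsulfanyl)-10-[(1S)-1-(triisopropylsilyloxy)prop-2-yn-1-yl]-2,9-dioxabicyclo[6.3.0]undec-5-ene (C1 not defined) | C#C[C@H](O[Si](C(C)C)(C(C)C)C(C)C)[C@H]1CC2(SCC)O[C@H]([C@@H](Br)CC)C/C=C\C[C@H]2O1
F5 | step 11 | (3S,5Z,8R,10R)-3-[(1S)-1-bromopropyl]-1-(ethanesulfonyl)-10-[(1S)-1-(triisopropylsilyloxy)prop-2-yn-1-yl]-2,9-dioxabicyclo[6.3.0]undec-5-ene (C1 not defined) | C#C[C@H](O[Si](C(C)C)(C(C)C)C(C)C)[C@H]1CC2(S(=O)(=O)CC)O[C@H]([C@@H](Br)CC)C/C=C\C[C@H]2O1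
F6 | step 1 | (±)-5-(trimethylsilyl)pent-1-en-4-yn-3-ol | C=CC(O)C#C[Si](C)(C)C
F7 | step 1 | (1S)-1-[(2R)-oxiran-2-yl]-3-(trimethylsilyl)prop-2-yn-1-ol | C[Si](C)(C)C#C[C@H](O)[C@H]1CO1
F8 | step 1 | {[(1S)-1-[(2R)-oxiran-2-yl]-3-(trimethylsilyl)prop-2-yn-1-yl]oxy}tri(propan-2-yl)silane | C[Si](C)(C)C#C[C@H](O[Si](C(C)C)(C(C)C)C(C)C)[C@H]1CO1
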